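J is the product we want, and its excess over G, its mirror image, measures how far J has run ahead of G. The charge and the earlier readings are these:

| setting | midnight | alpha | epsilon | theta | delta |
|---|---|---|---|---|---|
| E | 36 mM | 36 mM | 36 mM | 36 mM | 36 mM |
| X | 36 mM | 36 mM | 36 mM | 36 mM | 36 mM |
| Q | 4.5 equiv | 3.00 equiv | 3.00 equiv | 3.00 equiv | 3.00 equiv |
| temperature | 10 °C |  | 10 °C | 40 °C | 70 °C |
| remark | run made earlier | at 10 °C until 10 h, from then on at 70 °C |  |  |  |
| time |  | 20 h | 20 h | 20 h | 20 h |

midnight run (percent of the E and X together charged)

| time / min | J / % | G / % | E / % |
|---|---|---|---|
| 30.0 | 0.9 | 0.2 | 49.0 |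
| 60.0 | 1.7 | 0.2 | 48.2 |
| 90.0 | 3.2 | 0.9 | 47.0 |
| 120 | 4.0 | 0.2 | 46.4 |

(readings scatter by 0.3 percentage points)

- Q is single-handed; E and X are mirror images of each other, charged as a racemate, each of them at the stated concentration
- steps thought possible: 2 Q -> L; Q + E -> J; Q + X -> G
- an excess is the difference of the two amounts in percent of their sum
- the earlier runs do not show what temperature does; that part of a forecast is a guess
- an excess is below zero if the other one leads
- the handed part of Q does not stay in what it makes, so the products of the two hands are mirror images too

- the best flask by excess of J over G; "all alike" if 1.5 percentage points covers them all (alpha / epsilon / theta / delta / all alike)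
- excess of J over G at the end, alpha
- excess of J over G at the end, epsilon
- excess of J over G at the end, theta
- excess of J over G at the end, delta

We carry one quantity from the midnight run. There E fell from 0.5 of the charge to 46.4% in 120 min, a reading with a scatter of 0.3 percentage points. The step Q + E -> J holds one Q, so we scale this to 3.00 equiv of Q and get 40.1 h. This is the E-time, the pseudo-first-order time in which E falls to 36.8% of what it was while Q stays at its charge. G is harder to read: it lies between 0.2% and 0.9%, and we can say just that its last reading is smaller than J's 4.0%.

Epsilon and alpha look nearly the same, with one charge and one temperature up to 10 h. By then each has had 0.249 E-times, so we reckon that E stands at 77.9% of its own charge in both. Epsilon stays cold, and because its E-time is longer than its whole 20 h, we expect 60.8% of its E to remain, with J well ahead of G. Alpha spends its later hours at 70 °C. How far heat shortens the clocks is a guess, but 3.00 equiv of Q covers both hands, which together take 2 equiv. If heat carries X through as well, J and G end level in alpha, so we rank epsilon first.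

The forecast named epsilon, with 13% for alpha, 71% for epsilon, 35% for theta and 8% for delta, and held that “Delta and alpha drive both hands towards completion”. The flasks give epsilon as the best, with 1.78% for alpha, 87.0% for epsilon, 34.4% for theta and 0.265% for delta.

    2 Q → L (k = 0.00670 /M/min, Ea = 91.0 kJ/mol)
    Q + E → J (k = 0.284 /M/min, Ea = 58.0 kJ/mol)
    Q + X → G (k = 0.149 /M/min, Ea = 88.0 kJ/mol)
    (constants at 70 °C)

Epsilon keeps 63% of its E against our 60.8%, with Q down to 86.7% of its own charge. Alpha matches epsilon at 10.0 h, with X at 49.3% of the substrate charge, yet ends with X at 1.82%. Between delta and epsilon the excess differs by −87 points, and without what temperature does to Q + X -> G that difference stands at 11 points, so this is a part of the reason. The time given counts as well: epsilon left ten times as long has an excess of 68.7% instead of 87.0%. In a repeat of epsilon at 25 °C, the E-time becomes 11.6 h. Taking Q midway between its charge and its final 69.5%, we get 23.2% of E left, and the computed flask keeps 25%.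

The earlier runs and the new flask come from a simulation from invented constants; scatter was added.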